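## The problem

Target 34 is a furanoheliangolide. Its ten-membered carbocycle C1–C10 (ring A, germacrane numbering) has C3 and C10 tied by an oxygen atom, so that O, C3, C2, C1 and C10 form a 3(2H)-furanone (ring B). C6 and C7 carry a trans-fused α-methylene-γ-butyrolactone built from C11, C12 and C13 (ring C). Ring A also holds the 4Z alkene bearing the C15 hydroxymethyl group in conjugation with ring B, an isobutyrate at C8 and the methyl-bearing, fully substituted C10.

There are four stereocentres (6R, 7R, 8R, 10R). C6, C7 and C8 are contiguous and can steer one another, but C10 is separated from them by the C9 methylene group, so neither an open chain nor a floppy medium ring relays configuration to it. On a six-membered ring C7 controls C8 as its neighbour and C10 across the ring by plain facial bias, and C6 can be set last from C7 through allylic strain in the medium ring.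

The methylene lactone, the dienyl furanone with its acidic γ-position, the C8 ester and the allylic alcohol tolerate neither strong base nor hard nucleophiles. All organometallic and hydride chemistry must therefore be finished before they appear.

The enabling feature is that C1, C10, C9, C8, C7 and C6, with C14 on C10 and C11 on C7, are the p-menthane ring of carvone with C2–C5 wedged between C1 and C6. Drawing C1–C6 and deleting C3–C4 turns ring A into a 1-ethynyl-2-alkenylcyclohexanol, a 3-oxy-1,5-enyne set up for a [3,3] shift.

Below, α is the ring face of H7 and of the C10–O bond; β is the face of C11, C14 and the C8–O bond.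

## Retrosynthesis

**Ester and silyl groups.** The O–Si bond at C15 is cut (34 to 33), then the acyl–O bond at C8 (33 to alcohol 31 and isobutyryl chloride 32). 31 comes from the bis-silyl lactone 30. Carrying the ester earlier would expose it to the Grignard reagent, to KH and to a neighbouring C6 alkoxide. The price is a graded set of silyl ethers: TES at C10, TBS at C8, TBDPS at C15. The forward steps need selective loss of a secondary TBS ether beside a primary TBDPS ether, and an acylation that leaves the methylene lactone alone.

**Lactone, C6–O and the 4Z alkene.** 30 is the oxidised form of lactol 29, the closed form of hydroxy enal 28. 28 is traced by a retro-E1cB to the 5α,6α-epoxide 27, in which C4 is still sp3. The alternatives speak against themselves. Allylic oxidation at C6 of a finished 4-ene would have to compete with other allylic sites, and reduction of a 6-ketone would leave C6 to an unknown ring conformation. The epoxide uses the alkene that the key step leaves behind, draws C6 from C7, and lets ring B force the cis arrangement of C3 and C6. The forward steps need α-face epoxidation and removal of H4 by a mild base.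

**C12 oxidation.** 27 comes from enal 26, and 26 from isopropenyl compound 24 (C12–O cut). Oxidising C12 before the peracid step, not after, turns C11=C13 into an electron-poor acrolein. C5=C6 is then the only nucleophilic alkene left. The step count is the same in either order.

**Furanone.** The O–C3 bond of 24 is cut to give α'-hydroxy enone 23, the desilylated form of dienone 22. Cutting O–C10 instead would require stereocontrolled C–O formation at a tertiary centre inside the medium ring, whereas O–C3 uses the C10 carbinol as the nucleophile. The forward reaction must add oxygen to C3 and remove two hydrogens, which a closure mediated by divalent palladium does in one operation. A 5Z alkene is wanted in 22. The unit C4–C3–O–C10 of ring B is held antiperiplanar, and a 5E alkene beside it would put two trans units into the nine-membered oxacycle.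

**Ring A (key cut).** In 22 the bond C3–C4 is cut and C1–C6 is redrawn, which leads to carbinol 19. End-to-end closures at C2–C3, C5–C6 or C9–C10 would all need dilution, and C7, C8 and C10 would have to be set on a chain. The ring expansion needs neither. The precursor is a cyclohexane on which all three lasting centres already sit. The forward step needs a free C1 alkoxide and gauche ethynyl and alkenyl groups.

**The two side arms.** C1–C2 is cut (19 to ketone 17 and ethynylmagnesium bromide 18), then C6–C5 (17 to ketone 11 and bromide 15). Because C10 of 11 is quaternary, C6 is the only enolisable position. The alkenyl group must enter anti to the isopropenyl group and must not be scrambled afterwards, which calls for a weakly basic enolate.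

**C10–O.** 11 is traced through silyl enol ether 9 to enone 8. Epoxidising the enone would place oxygen on C10, but reductive opening would then break exactly that bond. Oxidising a regiodefined enol ether keeps the bond and also delivers it already silylated. Both ring substituents of 9 lie on the β face, so the oxidant has to come from α.

**C8–O.** 8 comes from 7, 6 and 5, and 5 from ketone 4 (C8–H cut). 4 comes from acetate 3, carveol 2 and (R)-carvone 1 (C8=O cut). Direct γ-oxygenation of 1 would place oxygen trans to the isopropenyl group. Going through the ketone allows a bulky hydride to give the cis alcohol.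

**Side-arm reagent.** Bromide 15 comes from silyl ether 13 of propargyl alcohol 12 by syn hydrometalation and halogenation.

## Roads not taken

**Alternative 1:** The cut is C9–C10. One-electron oxidation (anodic, or with the tetravalent cerium salt (NH4)2Ce(NO3)6) of the silylene-tethered siloxyfuran and enol silane A1 would join furan carbon C10 to enol carbon C9 and give A2.

- Merits: one step creates the quaternary centre, ring A and ring B at the correct oxidation level. The lactone stereocentres are already in place and the route would be shorter than the chosen one.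
- Weak points: C10 is formed during a medium-ring closure, with only a long tether and remote centres to bias it. The furan can also couple at C2, and the electron-rich dienyl furan is itself oxidisable. A2 still lacks C8 configuration (a ketone reduction next to an epimerisable C7) and the exocyclic methylene group.
- Comparison: this road is better in step economy. Against that, the chosen plan sets C8 and C10 on a chair by plain facial bias and needs no dilution.

**Alternative 2:** The cuts are C1–C2 and O–C3. Oxidation of aldoxime A3 and intramolecular nitrile oxide cycloaddition onto its terminal vinyl group would give isoxazoline A4, a masked 1,3-dicarbonyl unit.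

- Merits: the closure is neutral and tolerates the ester and the lactone, so it can come late. The mask leads to the classical acid closure of ring B.
- Weak points: all four stereocentres and the Z-trisubstituted diene must be built on an open chain. Dimerisation competes with the ten-membered closure, and regiochemistry is less secure in a constrained ring than between free partners. The N–O bond must be cleaved beside a diene, the resulting ketol oxidised, and the methylene group still added.
- Comparison: this road is superior in functional-group tolerance and convergence at ring closure. Against that, the chosen plan takes C7 from the chiral pool, derives C8 and C10 from it, and has an intramolecular, irreversible ring-forming step.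

**Alternative 3:** The cut is O–C10. A Lewis acid would let the C3 carbonyl oxygen of epoxy ketone A5 open the 1(10)-epoxide at C10 with inversion and give cyclic enol ether A6.

- Merits: the closure is biomimetic and stereospecific at C10, every sensitive group can already be present, and only oxidation of C1–OH and desilylation remain.
- Weak points: the hard part, a ten-membered ring with a 4Z enone and a defined trans-epoxide, is presupposed and not solved. A ketone oxygen is a poor nucleophile. The tertiary centre can ionise with loss of configuration, and transannular C–C bond formation is the usual fate of such epoxides.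
- Comparison: its endgame is shorter. The chosen plan answers the question this road leaves open, namely where ring A comes from.

Key step: step 14

Remark: germacrane atom numbers are also used for the six-membered precursors. C4 in 21–27 is drawn as formed, and its lability has no consequence because step 19 erases it.

## Steps

Step 1
Reactants: 1 (R)-(−)-carvone
Product: 2 (−)-cis-carveol (1R,5R; 1β-OH cis to the isopropenyl group)
Conditions: NaBH4, CeCl3·7H2O, MeOH, 0 °C
Reagents that add atoms: none
Why: Luche reduction gives clean 1,2-attack, and axial delivery of hydride from the α face should give the β alcohol. This centre only masks the ketone and is removed in step 7.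

Step 2
Reactants: 2 (−)-cis-carveol
Product: 3 cis-carvyl acetate (1R,5R)
Conditions: Ac2O, pyridine, DMAP (cat.), CH2Cl2, 0 °C to rt
Reagents that add atoms: acetic anhydride, CC(=O)OC(C)=O
Why: Standard DMAP-catalysed acetylation. The ester protects C1–O from the oxidant and deactivates the C1–H bond.

Step 3
Reactants: 3 cis-carvyl acetate
Product: 4 (4R,6R)-4-acetoxy-3-methyl-6-(prop-1-en-2-yl)cyclohex-2-en-1-one (C8 ketone)
Conditions: CrO3, 3,5-dimethylpyrazole, CH2Cl2, −20 °C
Reagents that add atoms: chromium trioxide, O=[Cr](=O)=O
Why: Allylic oxidation of a cyclohexene methylene group to the enone with the chromium trioxide–dimethylpyrazole complex. C8H2 is the only ring methylene group allylic to the trisubstituted alkene, and isopropenyl groups normally survive this reagent, as in oxidations of related terpenes.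

Step 4
Reactants: 4 C8 ketone
Product: 5 (1R,4R,5R)-4-hydroxy-2-methyl-5-(prop-1-en-2-yl)cyclohex-2-en-1-yl acetate (8β-OH cis to the isopropenyl group)
Conditions: LiBH(s-Bu)3, THF, −78 °C
Reagents that add atoms: none
Why: The fully substituted β-carbon of the enone blocks conjugate reduction, so the hindered borohydride reduces 1,2. It should approach from the α face, anti to the adjacent isopropenyl group, which sets C8 with oxygen on the β face. The acetate is inert at this temperature.

Step 5
Reactants: 5 8β-alcohol
Product: 6 8-O-TBS ether of 5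
Conditions: TBSOTf, 2,6-lutidine, CH2Cl2, −78 to 0 °C
Reagents that add atoms: tert-butyldimethylsilyl triflate, CC(C)(C)[Si](C)(C)OS(=O)(=O)C(F)(F)F
Why: Silyl triflate with a hindered base is the standard way to silylate a crowded secondary alcohol, and no stereocentre is touched.

Step 6
Reactants: 6 acetate
Product: 7 (1R,4R,5R)-4-(tert-butyldimethylsilyloxy)-2-methyl-5-(prop-1-en-2-yl)cyclohex-2-en-1-ol
Conditions: K2CO3 (cat.), MeOH, 0 °C to rt
Reagents that add atoms: none
Why: Transesterification removes the acetate. The TBS ether and both alkenes are stable to carbonate in methanol.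

Step 7
Reactants: 7 allylic alcohol
Product: 8 (4R,5R)-4-(tert-butyldimethylsilyloxy)-2-methyl-5-(prop-1-en-2-yl)cyclohex-2-en-1-one
Conditions: Dess–Martin periodinane, pyridine, CH2Cl2, 0 °C to rt
Reagents that add atoms: none
Why: Neutral oxidation of the allylic alcohol restores the carvone enone. The γ-silyloxy group has no pathway for elimination under these conditions.

Step 8
Reactants: 8 γ-silyloxy enone
Product: 9 C1(OTES)=C10 triethylsilyl enol ether (8β-OTBS and 7β-isopropenyl)
Conditions: Et3SiH, RhCl(PPh3)3 (1 mol %), THF, 50 °C
Reagents that add atoms: triethylsilane, CC[SiH](CC)CC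
Why: Rhodium-catalysed 1,4-hydrosilylation of an enone gives the tetrasubstituted silyl enol ether regiospecifically. Under these conditions the 1,1-disubstituted alkene is a poor substrate for the catalyst.

Step 9
Reactants: 9 silyl enol ether
Product: 11 (2R,4R,5R)-4-(tert-butyldimethylsilyloxy)-2-methyl-5-(prop-1-en-2-yl)-2-(triethylsilyloxy)cyclohexan-1-one, via siloxy epoxide 10 (not isolated)
Conditions: mCPBA (1.05 equiv), hexane–CH2Cl2, −20 to 0 °C
Reagents that add atoms: 3-chloroperoxybenzoic acid, OOC(=O)c1cccc(Cl)c1
Why: Rubottom oxidation. The electron-rich enol ether reacts far faster than the isopropenyl group, and the peracid should enter from the α face because the C7 and C8 substituents both shield the β face. Opening of 10 with an O-to-O silyl shift sets C10 and delivers it already protected.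

Step 10
Reactants: 12 propargyl alcohol
Product: 13 tert-butyl(diphenyl)(prop-2-yn-1-yloxy)silane
Conditions: TBDPSCl, imidazole, DMF, rt
Reagents that add atoms: tert-butyldiphenylsilyl chloride, CC(C)(C)[Si](Cl)(c1ccccc1)c1ccccc1
Why: Standard silylation. TBDPS is chosen so that it outlasts the TES and TBS ethers.

Step 11
Reactants: 13 propargyl silyl ether
Product: 15 (E)-(3-bromoallyloxy)(tert-butyl)diphenylsilane, via alkenylzirconocene chloride 14 (not isolated)
Conditions: Cp2ZrHCl, THF, rt; then NBS, 0 °C
Reagents that add atoms: N-bromosuccinimide, O=C1CCC(=O)N1Br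
Why: Hydrozirconation adds Zr–H syn with zirconium at the terminus, and bromination cleaves the C–Zr bond with retention, so the E bromide is expected.

Step 12
Reactants: 11 ketone; 15 (E)-alkenyl bromide
Product: 17 6α-[(E)-3-(TBDPS-oxy)prop-1-enyl] ketone (alkenyl trans to the isopropenyl group), via chlorozinc enolate 16 (not isolated)
Conditions: LiN(SiMe3)2, THF, −78 °C; ZnCl2, −78 °C to rt; 15, Pd2(dba)3 (2.5 mol %), P(t-Bu)3 (6 mol %), rt
Reagents that add atoms: none
Why: Negishi-type palladium-catalysed α-alkenylation of a ketone enolate. C6 is the only enolisable position, and the C–C bond should form on the α face, anti to the neighbouring isopropenyl group. The weakly basic zinc enolate is chosen so that the more acidic β,γ-unsaturated product is neither epimerised nor brought into conjugation.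

Step 13
Reactants: 17 6α-alkenyl ketone; 18 ethynylmagnesium bromide
Product: 19 1α-ethynyl-6α-alkenyl-cyclohexan-1β-ol (8β-OTBS; 10α-OTES)
Conditions: LaCl3·2LiCl, THF, −78 to −30 °C
Reagents that add atoms: none
Why: Lanthanide-promoted 1,2-addition suppresses enolisation of the sensitive ketone. The slim acetylide should attack axially from the α face, away from the axial C14 methyl group and the β substituents, which places the ethynyl group axial and gauche to the equatorial alkenyl group.

Step 14
Reactants: 19 ethynyl carbinol
Product: 22 (2Z,5Z)-cyclodeca-2,5-dienone (4-CH2OTBDPS; 7β-isopropenyl; 8β-OTBS; 10α-OTES), via potassium alkoxide 20 (not isolated), via potassium allenolate 21 (not isolated)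
Conditions: KH (1.05 equiv), 18-crown-6, THF, 0 °C to rt; inverse quench into AcOH–THF, −78 °C
Reagents that add atoms: none
Why: Deprotonation gives alkoxide 20, whose crown-separated oxyanion weakens the adjacent C1–C6 bond, so that the 3-oxido-1,5-enyne C3≡C2–C1–C6–C5=C4 undergoes a concerted [3,3] shift in which C3–C4 forms as C1–C6 breaks. The closest known reaction type is the anionic oxy-Cope ring expansion of 1-alkynyl- and 1-alkenyl-2-alkenylcyclohexanols to cyclodecenones. Ring A is not closed end to end but arises by four-carbon enlargement through a six-centre chair-like array, so neither dilution nor an endo/exo preference is at issue. With the ethynyl group axial and the alkenyl group equatorial, C10 is pseudo-equatorial and C7 pseudo-axial in that array, which makes C5=C6 Z, the geometry that a ten-membered ring already holding an allenolate accommodates best; the syn-axial contact of C14 with the 8-OTBS group is released as the ring opens. C4 is set by suprafacial transfer from C6 across the E alkene, the new bond forming on the face from which C1 departs, and this centre is erased in step 19. The shift is irreversible because it ends in the delocalised allenolate 21, and the cold inverse quench should protonate C2 from the side of H3 to give the 2Z enone before H4 can be removed. Chemoselectivity rests on the oxyanion: the neutral 1,5-diene C4=C5–C6–C7–C11=C13 lacks the acceleration and stays untouched at this temperature, and a slight excess of amine-free KH avoids metalation of the alkyne C–H and leaves no proton shuttle.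

Step 15
Reactants: 22 dienone
Product: 23 10α-hydroxy-(2Z,5Z)-dienone
Conditions: HF·pyridine, pyridine, THF, 0 °C
Reagents that add atoms: none
Why: Buffered fluoride removes the least hindered silyl group (TES), while the TBS and TBDPS ethers are much slower. The medium is too weakly basic to move the skipped diene.

Step 16
Reactants: 23 α'-hydroxy enone
Product: 24 3,10-oxa-bridged 3(2H)-furanone with 5Z alkene
Conditions: PdCl2(MeCN)2 (10 mol %), CuCl (20 mol %), Na2HPO4, O2 (1 atm), DME, 50 °C
Reagents that add atoms: none
Why: Wacker-type oxidative cyclisation of an α'-hydroxy enone to a 3(2H)-furanone. Divalent palladium activates C2=C3 for the 5-endo attack of the C10 hydroxyl group on C3, which a free alkoxide resists. The resulting palladium enolate can equilibrate at C2 and loses H3 by β-hydride elimination, and oxygen with copper reoxidises zerovalent palladium.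

Step 17
Reactants: 24 furanone
Product: 26 C12 enal (7β-acrolein unit), via allylic alcohol 25 (not isolated)
Conditions: SeO2 (0.3 equiv), t-BuOOH, CH2Cl2, 0 °C to rt; crude, then Dess–Martin periodinane, pyridine, CH2Cl2, 0 °C
Reagents that add atoms: selenium dioxide, O=[Se]=O; tert-butyl hydroperoxide, CC(C)(C)OO
Why: Selenium dioxide allylic oxidation (ene reaction, then [2,3] shift) prefers the 1,1-disubstituted alkene and its methyl group. The allylic hydrogens H4 and H7 of the 5Z alkene lie in the alkene plane and are badly aligned for the ene step. The second stage converges alcohol and aldehyde to the enal.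

Step 18
Reactants: 26 enal
Product: 27 5α,6α-epoxide (cis)
Conditions: mCPBA, CH2Cl2, 0 °C to rt
Reagents that add atoms: 3-chloroperoxybenzoic acid, OOC(=O)c1cccc(Cl)c1
Why: Prilezhaev epoxidation of the only nucleophilic alkene left, since the acrolein and the furanone double bonds are electron-poor. Allylic 1,3-strain across the Z alkene holds H7 and H4 in the alkene plane and places ring atoms C8 and C3 on one face. The peracid should therefore add to the open α face and set C6 with the configuration of the target.

Step 19
Reactants: 27 epoxide
Product: 29 6,12-lactol (mixture at C12; 4Z alkene), via hydroxy enal 28 (not isolated)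
Conditions: DBU, CH2Cl2, 0 °C to rt
Reagents that add atoms: none
Why: Vinylogous E1cB opening. H4 is the γ-hydrogen of the furanone and lies next to the epoxide, so an amidine base should suffice. The C5–O bond breaks while C6–O is retained, and rings A and B allow only the cis arrangement of C3 and C6, which is the 4Z alkene. The freed 6α-hydroxyl group closes onto the aldehyde.

Step 20
Reactants: 29 lactol
Product: 30 α-methylene-γ-butyrolactone (8β-OTBS; 15-OTBDPS)
Conditions: Dess–Martin periodinane, pyridine, CH2Cl2, rt
Reagents that add atoms: none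
Why: Oxidation of a lactol to the lactone under neutral conditions. No other free hydroxyl group is present.

Step 21
Reactants: 30 bis-silyl lactone
Product: 31 8β-alcohol (15-OTBDPS)
Conditions: aq HF (48 %), MeCN, 0 °C
Reagents that add atoms: none
Why: Under acidic fluoride a TBS ether is cleaved much faster than a TBDPS ether. The lactone, the furanone and the diene are stable to these non-nucleophilic conditions.

Step 22
Reactants: 31 8β-alcohol; 32 isobutyryl chloride
Product: 33 8-O-isobutyrate (15-OTBDPS)
Conditions: Et3N, DMAP (cat.), CH2Cl2, 0 °C to rt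
Reagents that add atoms: none
Why: DMAP-catalysed acylation of the only free hydroxyl group. The configuration at C8 is retained because only the O–H bond reacts.

Step 23
Reactants: 33 silyl ether
Product: 34 target compound CNP0176924.3
Conditions: HF·pyridine (excess), THF, 0 °C to rt
Reagents that add atoms: none
Why: Fluoride-mediated cleavage of the primary allylic TBDPS ether in a mildly acidic medium avoids conjugate addition to the methylene lactone and acyl migration.

## Compound list

1 | (R)-(−)-carvone | CC1=CC[C@H](CC1=O)C(C)=C | starting material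
2 | (−)-cis-carveol | CC1=CC[C@H](C[C@H]1O)C(C)=C | intermediate
3 | cis-carvyl acetate | CC1=CC[C@H](C[C@H]1OC(C)=O)C(C)=C | intermediate
4 | (4R,6R)-4-acetoxy-3-methyl-6-(prop-1-en-2-yl)cyclohex-2-en-1-one | CC1=CC(=O)[C@H](C[C@H]1OC(C)=O)C(C)=C | intermediate
5 | (1R,4R,5R)-4-hydroxy-2-methyl-5-(prop-1-en-2-yl)cyclohex-2-en-1-yl acetate | CC1=C[C@@H](O)[C@H](C[C@H]1OC(C)=O)C(C)=C | intermediate
6 | 8-O-TBS ether of 5 | CC1=C[C@@H](O[Si](C)(C)C(C)(C)C)[C@H](C[C@H]1OC(C)=O)C(C)=C | intermediate
7 | (1R,4R,5R)-4-(TBS-oxy)-2-methyl-5-(prop-1-en-2-yl)cyclohex-2-en-1-ol | CC1=C[C@@H](O[Si](C)(C)C(C)(C)C)[C@H](C[C@H]1O)C(C)=C | intermediate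
8 | (4R,5R)-4-(TBS-oxy)-2-methyl-5-(prop-1-en-2-yl)cyclohex-2-en-1-one | CC1=C[C@@H](O[Si](C)(C)C(C)(C)C)[C@H](CC1=O)C(C)=C | intermediate
9 | C1(OTES)=C10 silyl enol ether | CC1=C(O[Si](CC)(CC)CC)C[C@H](C(C)=C)[C@H](O[Si](C)(C)C(C)(C)C)C1 | intermediate
10 | 1α,10α-siloxy epoxide | C[C@]12O[C@@]1(O[Si](CC)(CC)CC)C[C@H](C(C)=C)[C@H](O[Si](C)(C)C(C)(C)C)C2 | intermediate
11 | (2R,4R,5R)-4-(TBS-oxy)-2-methyl-5-(prop-1-en-2-yl)-2-(TES-oxy)cyclohexan-1-one | O=C1C[C@H](C(C)=C)[C@H](O[Si](C)(C)C(C)(C)C)C[C@@]1(C)O[Si](CC)(CC)CC | intermediate
12 | propargyl alcohol | C#CCO | starting material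
13 | propargyl TBDPS ether | C#CCO[Si](c1ccccc1)(c1ccccc1)C(C)(C)C | intermediate
14 | (E)-alkenylzirconocene chloride (cyclopentadienyl rings written σ-bonded) | Cl[Zr](/C=C/CO[Si](c1ccccc1)(c1ccccc1)C(C)(C)C)(C1C=CC=C1)C1C=CC=C1 | intermediate
15 | (E)-3-bromoallyl TBDPS ether | Br/C=C/CO[Si](c1ccccc1)(c1ccccc1)C(C)(C)C | intermediate
16 | chlorozinc enolate of 11 | Cl[Zn]OC1=C[C@H](C(C)=C)[C@H](O[Si](C)(C)C(C)(C)C)C[C@@]1(C)O[Si](CC)(CC)CC | intermediate
17 | 6α-alkenyl ketone | O=C1[C@@H](/C=C/CO[Si](c2ccccc2)(c2ccccc2)C(C)(C)C)[C@H](C(C)=C)[C@H](O[Si](C)(C)C(C)(C)C)C[C@@]1(C)O[Si](CC)(CC)CC | intermediate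
18 | ethynylmagnesium bromide | C#C[Mg]Br | starting material
19 | 1α-ethynyl-6α-alkenylcyclohexan-1β-ol | C#C[C@@]1(O)[C@@H](/C=C/CO[Si](c2ccccc2)(c2ccccc2)C(C)(C)C)[C@H](C(C)=C)[C@H](O[Si](C)(C)C(C)(C)C)C[C@@]1(C)O[Si](CC)(CC)CC | intermediate
20 | potassium alkoxide of 19 | [K+].C#C[C@@]1([O-])[C@@H](/C=C/CO[Si](c2ccccc2)(c2ccccc2)C(C)(C)C)[C@H](C(C)=C)[C@H](O[Si](C)(C)C(C)(C)C)C[C@@]1(C)O[Si](CC)(CC)CC | intermediate
21 | ten-membered potassium allenolate | [K+].[O-]C1=C=C[C@H](CO[Si](c2ccccc2)(c2ccccc2)C(C)(C)C)/C=C\[C@H](C(C)=C)[C@H](O[Si](C)(C)C(C)(C)C)C[C@@]1(C)O[Si](CC)(CC)CC | intermediate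
22 | (2Z,5Z)-cyclodeca-2,5-dienone | O=C1/C=C\[C@H](CO[Si](c2ccccc2)(c2ccccc2)C(C)(C)C)/C=C\[C@H](C(C)=C)[C@H](O[Si](C)(C)C(C)(C)C)C[C@@]1(C)O[Si](CC)(CC)CC | intermediate
23 | 10α-hydroxy-(2Z,5Z)-dienone | O=C1/C=C\[C@H](CO[Si](c2ccccc2)(c2ccccc2)C(C)(C)C)/C=C\[C@H](C(C)=C)[C@H](O[Si](C)(C)C(C)(C)C)C[C@@]1(C)O | intermediate
24 | oxa-bridged furanone with 5Z alkene | O=C1C=C2[C@H](CO[Si](c3ccccc3)(c3ccccc3)C(C)(C)C)/C=C\[C@H](C(C)=C)[C@H](O[Si](C)(C)C(C)(C)C)C[C@@]1(C)O2 | intermediate
25 | C12 allylic alcohol | O=C1C=C2[C@H](CO[Si](c3ccccc3)(c3ccccc3)C(C)(C)C)/C=C\[C@H](C(=C)CO)[C@H](O[Si](C)(C)C(C)(C)C)C[C@@]1(C)O2 | intermediate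
26 | C12 enal | O=C1C=C2[C@H](CO[Si](c3ccccc3)(c3ccccc3)C(C)(C)C)/C=C\[C@H](C(=C)C=O)[C@H](O[Si](C)(C)C(C)(C)C)C[C@@]1(C)O2 | intermediate
27 | 5α,6α-epoxy enal | O=C1C=C2[C@H](CO[Si](c3ccccc3)(c3ccccc3)C(C)(C)C)[C@H]3O[C@H]3[C@H](C(=C)C=O)[C@H](O[Si](C)(C)C(C)(C)C)C[C@@]1(C)O2 | intermediate
28 | 6α-hydroxy-4Z-dienyl enal | O=CC(=C)[C@H]1[C@H](O)/C=C(/CO[Si](c3ccccc3)(c3ccccc3)C(C)(C)C)C2=CC(=O)[C@@](C)(C[C@H]1O[Si](C)(C)C(C)(C)C)O2 | intermediate
29 | 6,12-lactol (C12 epimers) | C=C1C(O)O[C@@H]2/C=C(/CO[Si](c4ccccc4)(c4ccccc4)C(C)(C)C)C3=CC(=O)[C@@](C)(C[C@@H](O[Si](C)(C)C(C)(C)C)[C@@H]12)O3 | intermediate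
30 | bis-silyl α-methylene lactone | C=C1C(=O)O[C@@H]2/C=C(/CO[Si](c4ccccc4)(c4ccccc4)C(C)(C)C)C3=CC(=O)[C@@](C)(C[C@@H](O[Si](C)(C)C(C)(C)C)[C@@H]12)O3 | intermediate
31 | 8β-alcohol | C=C1C(=O)O[C@@H]2/C=C(/CO[Si](c4ccccc4)(c4ccccc4)C(C)(C)C)C3=CC(=O)[C@@](C)(C[C@@H](O)[C@@H]12)O3 | intermediate
32 | isobutyryl chloride | CC(C)C(=O)Cl | starting material
33 | 8-O-isobutyrate with 15-OTBDPS | C=C1C(=O)O[C@@H]2/C=C(/CO[Si](c4ccccc4)(c4ccccc4)C(C)(C)C)C3=CC(=O)[C@@](C)(C[C@@H](OC(=O)C(C)C)[C@@H]12)O3 | intermediate
34 | CNP0176924.3 | C=C1C(=O)O[C@@H]2/C=C(/CO)C3=CC(=O)[C@@](C)(C[C@@H](OC(=O)C(C)C)[C@@H]12)O3 | target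

## Step count and weakest steps

Total: 23 steps. Longest linear sequence: 21 steps (steps 1–9 and 12–23, from 1).

**Step 14 (key step).** The most likely failure is proton transfer before the quench. The strongly basic allenolate or unreacted alkoxide can pick up H4 or the alkyne hydrogen, and the double bonds then drift into conjugation. Loss of acetylide from the alkoxide, a reversible O-to-O shift of the TES group that slows the reaction, and erosion of the C5=C6 geometry through the ring-flipped chair are further risks.

The fallback keeps the ring expansion but avoids the allenolate. It sets out from 17: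

- Vinylmagnesium bromide with LaCl3·2LiCl gives the divinyl carbinol F1.
- KH and 18-crown-6, followed by Me3SiCl, give the ten-membered trimethylsilyl enol ether F2 by way of an ordinary, less basic enolate.
- Saegusa–Ito oxidation with Pd(OAc)2 in MeCN introduces C2=C3 under neutral conditions and gives the (2E,5Z)-dienone F3.
- HF·pyridine gives the hydroxy dienone F4.
- The conditions of step 16 convert F4 into 24, where the route is rejoined.

**Step 3.** Hydrogen abstraction at C7 or at the isopropenyl methyl group, over-oxidation, and migration of the isopropenyl double bond into conjugation with the new ketone can all lower the return.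

The fallback installs C8–O by enolate chemistry instead of C–H oxidation. It sets out from 1:

- Equilibrating silylation (TBSOTf, Et3N) gives the linear dienol silyl ether F5.
- Vinylogous Rubottom oxidation with mCPBA gives the 8α-hydroxy enone F6.
- Mitsunobu inversion with 4-nitrobenzoic acid, PPh3 and diisopropyl azodicarboxylate gives the 8β-ester F7.
- Methanolysis gives the 8β-hydroxy enone F8.
- Silylation as in step 5 returns to 8.

**Step 12.** Coupling at the hindered C6 may be slow. Proton exchange between the zinc enolate and the more acidic product can then epimerise C6 or move the alkene into conjugation.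

The fallback reverses the polarity. It sets out from 11:

- LiN(SiMe3)2 followed by NBS at −78 °C gives the 6α-bromo ketone F9.
- Nickel-catalysed cross-coupling (NiCl2(dme), a bipyridine ligand) of F9 with alkenylzirconocene 14 under neutral conditions returns to 17.

**Step 16.** Palladium may bind the skipped diene and abstract H4 to form an allyl complex, or it may isomerise the alkenes faster than it closes the ring.

The fallback separates ring closure from oxidation. It sets out from 23:

- Camphorsulfonic acid in CH2Cl2 promotes the acid-catalysed oxa-Michael closure to the saturated bicyclic ketone F10.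
- Deprotonation at C2 with LiN(SiMe3)2 and treatment with N-tert-butylbenzenesulfinimidoyl chloride at −78 °C dehydrogenates F10 to 24.

**Step 18.** The flanking C11 and C15 groups may make the alkene sluggish, and facial selectivity may be poor or even reversed if the ring adopts another conformation.

The fallback forms the C6–O bond with inversion instead of retention, so the other epoxide face also leads to the correct lactone. It sets out from 26:

- Pinnick oxidation (NaClO2, NaH2PO4, 2-methyl-2-butene) gives the acid F11.
- Epoxidation on the β face gives the epoxy acid F12.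
- The carboxyl group of F12 opens the epoxide at C6 from the rear to give the 5β-hydroxy lactone F13.
- MsCl and Et3N give the mesylate F14.
- DBU eliminates F14 across C4–C5 and returns to 30.

## Further compounds

F1 | step 14 | 1α-vinyl-6α-alkenylcyclohexan-1β-ol | C=C[C@@]1(O)[C@@H](/C=C/CO[Si](c2ccccc2)(c2ccccc2)C(C)(C)C)[C@H](C(C)=C)[C@H](O[Si](C)(C)C(C)(C)C)C[C@@]1(C)O[Si](CC)(CC)CC
F2 | step 14 | ten-membered trimethylsilyl enol ether (5Z) | C[Si](C)(C)OC1=CC[C@H](CO[Si](c2ccccc2)(c2ccccc2)C(C)(C)C)/C=C\[C@H](C(C)=C)[C@H](O[Si](C)(C)C(C)(C)C)C[C@@]1(C)O[Si](CC)(CC)CC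
F3 | step 14 | (2E,5Z)-cyclodeca-2,5-dienone | O=C1/C=C/[C@H](CO[Si](c2ccccc2)(c2ccccc2)C(C)(C)C)/C=C\[C@H](C(C)=C)[C@H](O[Si](C)(C)C(C)(C)C)C[C@@]1(C)O[Si](CC)(CC)CC
F4 | step 14 | 10α-hydroxy-(2E,5Z)-dienone | O=C1/C=C/[C@H](CO[Si](c2ccccc2)(c2ccccc2)C(C)(C)C)/C=C\[C@H](C(C)=C)[C@H](O[Si](C)(C)C(C)(C)C)C[C@@]1(C)O
F5 | step 3 | linear dienol TBS ether of carvone | CC1=C(O[Si](C)(C)C(C)(C)C)C[C@H](C(C)=C)C=C1
F6 | step 3 | 8α-hydroxy enone (hydroxyl trans to isopropenyl) | CC1=C[C@H](O)[C@H](CC1=O)C(C)=C
F7 | step 3 | 8β-(4-nitrobenzoyloxy) enone | CC1=C[C@@H](OC(=O)c2ccc(cc2)[N+](=O)[O-])[C@H](CC1=O)C(C)=C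
F8 | step 3 | 8β-hydroxy enone | CC1=C[C@@H](O)[C@H](CC1=O)C(C)=C
F9 | step 12 | 6α-bromo ketone | O=C1[C@@H](Br)[C@H](C(C)=C)[C@H](O[Si](C)(C)C(C)(C)C)C[C@@]1(C)O[Si](CC)(CC)CC
F10 | step 16 | saturated 3,10-oxa-bridged ketone | O=C1C[C@@H]2[C@H](CO[Si](c3ccccc3)(c3ccccc3)C(C)(C)C)/C=C\[C@H](C(C)=C)[C@H](O[Si](C)(C)C(C)(C)C)C[C@@]1(C)O2
F11 | step 18 | C12 carboxylic acid | O=C1C=C2[C@H](CO[Si](c3ccccc3)(c3ccccc3)C(C)(C)C)/C=C\[C@H](C(=C)C(=O)O)[C@H](O[Si](C)(C)C(C)(C)C)C[C@@]1(C)O2
F12 | step 18 | 5β,6β-epoxy acid | O=C1C=C2[C@H](CO[Si](c3ccccc3)(c3ccccc3)C(C)(C)C)[C@@H]3O[C@@H]3[C@H](C(=C)C(=O)O)[C@H](O[Si](C)(C)C(C)(C)C)C[C@@]1(C)O2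
F13 | step 18 | 5β-hydroxy lactone | C=C1C(=O)O[C@@H]2[C@@H](O)[C@@H](CO[Si](c4ccccc4)(c4ccccc4)C(C)(C)C)C3=CC(=O)[C@@](C)(C[C@@H](O[Si](C)(C)C(C)(C)C)[C@@H]12)O3
F14 | step 18 | 5β-mesyloxy lactone | C=C1C(=O)O[C@@H]2[C@@H](OS(C)(=O)=O)[C@@H](CO[Si](c4ccccc4)(c4ccccc4)C(C)(C)C)C3=CC(=O)[C@@](C)(C[C@@H](O[Si](C)(C)C(C)(C)C)[C@@H]12)O3
A1 | alternative 1 | diisopropylsilylene-linked 3-siloxyfuran and enol silane (C9–C10 open) | O=C1C[C@H]2[C@H](O1)/C=C(/CO[Si](C)(C)C(C)(C)C)c3cc(O[Si](C(C)C)(C(C)C)OC2=C)c(C)o3
A2 | alternative 1 | furanone-bridged ten-membered 8-ketone with saturated lactone | O=C1C[C@H]2[C@H](O1)/C=C(/CO[Si](C)(C)C(C)(C)C)C3=CC(=O)[C@@](C)(CC2=O)O3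
A3 | alternative 2 | C1 aldoxime with terminal diene (C1–C2 open) | ON=C[C@](C)(O[Si](CC)(CC)CC)C[C@@H](OC(=O)C(C)C)[C@H]1CC(=O)O[C@@H]1/C=C(/CO[Si](C)(C)C(C)(C)C)C=C
A4 | alternative 2 | isoxazoline-bridged ten-membered carbocycle | O=C1C[C@H]2[C@H](O1)/C=C(/CO[Si](C)(C)C(C)(C)C)[C@@H]3CC(=NO3)[C@](C)(O[Si](CC)(CC)CC)C[C@H]2OC(=O)C(C)C
A5 | alternative 3 | 1(10)-epoxy-3-oxo-4Z-germacranolide | C=C1C(=O)O[C@@H]2/C=C(/CO[Si](C)(C)C(C)(C)C)C(=O)C[C@@H]3O[C@@]3(C)C[C@@H](OC(=O)C(C)C)[C@@H]12
A6 | alternative 3 | 1-hydroxy-3,10-epoxy-2,4-diene | C=C1C(=O)O[C@@H]2/C=C(/CO[Si](C)(C)C(C)(C)C)C3=C[C@H](O)[C@@](C)(C[C@@H](OC(=O)C(C)C)[C@@H]12)O3
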